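**Strategy.** Punaglandin 8 is cut at the C7–C8 aldol bond and, in the ring, at C10=C11 and C8–C12 (prostanoid numbering: ring C8–C12, C9 ketone, C10 chloride, C12 carbinol). The 4-hydroxycyclopent-2-enone ring is read as a [3+2] union in which C11–C12 is a masked 1,2-ketoaldehyde and C8–C9–C10 a chloroacetonyl ylide. In one flask the γ-anion of the chloro keto ylide adds to the ketone of a chiral keto aminal (C8–C12 bond, C12 configuration), the aminal is cleaved, and intramolecular Wittig closure forms C10=C11. C7 and C8 are then relayed from C12 in a single aldol with the (Z)-enal of the upper chain.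

Key step: step 6

Assumption: the facial sense of the addition in step 6 is taken from the magnesium chelate model used for Grignard additions to keto aminals of 2-(anilinomethyl)pyrrolidine. On that model the (R)-diamine should lead to (12S). Both enantiomers of the diamine are commercial, so an opposite sense would only change the diamine used in step 3.

**Step 1**
Reactants: 1 hept-1-yne; 2 2-(diethoxymethyl)oxirane (glycidaldehyde diethyl acetal, racemic)
Product: 3 1,1-diethoxydec-4-yn-2-ol (racemic)
Conditions: n-BuLi, THF, −78 °C; BF3·OEt2; then 2, −78 °C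
Reagents that add atoms: none
Why: BF3-promoted opening of the terminal epoxide by the lithium acetylide at its CH2 carbon should give the homopropargylic alcohol, and since the carbinol centre is oxidised in step 4 the racemic epoxide suffices.

**Step 2**
Reactants: 3 1,1-diethoxydec-4-yn-2-ol
Product: 4 (Z)-1,1-diethoxydec-4-en-2-ol (racemic)
Conditions: H2 (1 atm), Lindlar catalyst, quinoline, EtOAc, rt
Reagents that add atoms: none
Why: Lindlar semi-hydrogenation delivers H2 syn to the alkyne and should give the (Z)-alkene without touching the acetal.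

**Step 3**
Reactants: 4 (Z)-1,1-diethoxydec-4-en-2-ol; 5 (R)-2-(anilinomethyl)pyrrolidine
Product: 7 (Z)-1-[(2-exo,5R)-3-phenyl-1,3-diazabicyclo[3.3.0]oct-2-yl]non-3-en-1-ol (both carbinol epimers), via (Z)-2-hydroxydec-4-enal 6 (not isolated)
Conditions: 1 M aq. HCl, THF, rt; NaHCO3, extraction; then 5, MgSO4, CH2Cl2, rt
Reagents that add atoms: none
Why: Acetal hydrolysis followed by aminal formation with the 1,2-diamine should give the cis-fused bicyclic aminal with the side chain on the convex face (cis to H-5) under thermodynamic control, and both carbinol epimers lead to the same ketone.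

**Step 4**
Reactants: 7 hydroxy aminal
Product: 8 (Z)-1-[(2-exo,5R)-3-phenyl-1,3-diazabicyclo[3.3.0]oct-2-yl]non-3-en-1-one (keto aminal)
Conditions: (COCl)2, DMSO, CH2Cl2, −78 °C; i-Pr2NEt, −78 → −40 °C; pH 7 buffer
Reagents that add atoms: none
Why: Swern oxidation at low temperature with a cold neutral quench should give the β,γ-unsaturated ketone without moving the (Z)-alkene into conjugation and without affecting the tertiary amine and N-aryl nitrogens of the aminal.

**Step 5**
Reactants: 9 1-(triphenylphosphoranylidene)propan-2-one
Product: 10 1-chloro-1-(triphenylphosphoranylidene)propan-2-one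
Conditions: NCS (1.0 equiv), CH2Cl2, −20 °C → rt; water wash
Reagents that add atoms: N-chlorosuccinimide, O=C1CCC(=O)N1Cl
Why: Electrophilic chlorination of the stabilised ylide at carbon gives the chlorophosphonium salt, which the succinimide anion deprotonates to the chloro ylide.

**Step 6**
Reactants: 10 1-chloro-1-(triphenylphosphoranylidene)propan-2-one; 8 keto aminal
Product: 14 (S)-2-chloro-4-hydroxy-4-[(Z)-oct-2-en-1-yl]cyclopent-2-en-1-one, via bromomagnesium ylide-enolate 11 (not isolated), via aldol adduct aminal 12 (not isolated), via hydroxy aldehyde ylide 13 (not isolated)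
Conditions: LDA (1.0 equiv), THF, −78 °C; MgBr2·OEt2; 8, −78 °C; 2% aq. HCl, 0 °C; NaHCO3 to pH 7–8, rt → 40 °C
Reagents that add atoms: none
Why: γ-Deprotonation of the keto-stabilised ylide gives a cross-conjugated ylide-enolate whose terminal carbon (C8) adds as the bromomagnesium enolate to the ketone (C12) of 8; dilute acid then cleaves the aminal to the α-hydroxy aldehyde while the ylide rests as its phosphonium salt, and at pH 7–8 the ylide is regenerated (the diamine stays protonated) and condenses with the aldehyde to form C10=C11. The closest known reaction types are the aldol/intramolecular Wittig cyclopentenone annulation of glyoxals with acyl ylides and the chelation-controlled addition of Grignard reagents to keto aminals of 2-(anilinomethyl)pyrrolidine. The five-membered ring closes in the Wittig step by 5-exo-trig attack of the ylide carbon on the aldehyde, and collapse of the bicyclic oxaphosphetane can only give the cis ring alkene. C12 is the only new stereocentre and is controlled by the aminal: magnesium is expected to bridge the ketone oxygen and the bridgehead nitrogen, so that the enolate attacks the face remote from the N-phenyl group. The step needs ketone-over-aldehyde chemoselectivity, secured by the aminal mask, a C8 rather than C13 nucleophile, secured by preforming the ylide-enolate, and addition rather than proton transfer, favoured by −78 °C and the magnesium counter-ion.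

**Step 7**
Reactants: 15 (4-carboxybutyl)triphenylphosphonium bromide; 16 (tert-butyldimethylsilyloxy)acetaldehyde
Product: 17 (Z)-7-[(tert-butyldimethylsilyl)oxy]hept-5-enoic acid
Conditions: NaHMDS (2.1 equiv), THF, 0 → −78 °C; 16, −78 °C → rt; dilute acid work-up
Reagents that add atoms: none
Why: Wittig olefination with the non-stabilised carboxylate ylide under salt-free conditions should give the (Z)-alkene under kinetic control.

**Step 8**
Reactants: 17 (Z)-7-[(tert-butyldimethylsilyl)oxy]hept-5-enoic acid
Product: 18 methyl (Z)-7-hydroxyhept-5-enoate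
Conditions: AcCl (0.2 equiv), MeOH, 0 °C → rt
Reagents that add atoms: methanol, CO
Why: Methanolic HCl should effect Fischer esterification and cleavage of the primary silyl ether in one operation, and the (Z)-allylic alcohol should be configurationally stable under these conditions.

**Step 9**
Reactants: 18 methyl (Z)-7-hydroxyhept-5-enoate
Product: 19 methyl (Z)-7-oxohept-5-enoate
Conditions: Dess–Martin periodinane, NaHCO3, CH2Cl2, 0 °C; used at once
Reagents that add atoms: none
Why: Buffered Dess–Martin oxidation of the allylic alcohol is neutral and fast, so the (Z)-enal should form without isomerisation if it is used immediately.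

**Step 10**
Reactants: 14 (S)-2-chloro-4-hydroxy-4-[(Z)-oct-2-en-1-yl]cyclopent-2-en-1-one; 19 methyl (Z)-7-oxohept-5-enoate
Product: 21 methyl (5Z,7S)-7-hydroxy-7-[(1R,2S)-4-chloro-2-hydroxy-2-[(Z)-oct-2-en-1-yl]-5-oxocyclopent-3-en-1-yl]hept-5-enoate, via dilithium alkoxide enolate 20 (not isolated)
Conditions: LDA (2.2 equiv), THF, −78 °C; 19, −78 °C; AcOH, −78 °C
Reagents that add atoms: none
Why: In this lithium aldol addition the aldehyde is expected to approach C8 on the face of the lithium alkoxide, anti to the octenyl chain, which sets 8R (new chain trans to the octenyl group), and the ring-locked (E)-enolate should pass through a Zimmerman–Traxler chair to the anti aldol, which sets 7S.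

**Step 11**
Reactants: 21 aldol diol
Product: 22 punaglandin 8
Conditions: Ac2O, pyridine, CH2Cl2, 0 °C → rt (no DMAP)
Reagents that add atoms: acetic anhydride, CC(=O)OC(C)=O
Why: Acylation with Ac2O/pyridine should acetylate only the secondary allylic C7 hydroxyl, because the tertiary C12 hydroxyl is inert without an acyl-transfer catalyst and the mild conditions disfavour β-elimination of the new acetate.

**Compound list**

1 | hept-1-yne | CCCCCC#C | starting material
2 | 2-(diethoxymethyl)oxirane (racemic) | CCOC(OCC)C1CO1 | starting material
3 | 1,1-diethoxydec-4-yn-2-ol (racemic) | CCCCCC#CCC(O)C(OCC)OCC | intermediate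
4 | (Z)-1,1-diethoxydec-4-en-2-ol (racemic) | CCCCC/C=C\CC(O)C(OCC)OCC | intermediate
5 | (R)-2-(anilinomethyl)pyrrolidine | c1ccc(cc1)NC[C@H]1CCCN1 | starting material
6 | (Z)-2-hydroxydec-4-enal (racemic, not isolated) | CCCCC/C=C\CC(O)C=O | intermediate
7 | (Z)-1-[(2-exo,5R)-3-phenyl-1,3-diazabicyclo[3.3.0]oct-2-yl]non-3-en-1-ol, side chain cis to H-5, both carbinol epimers | CCCCC/C=C\CC(O)[C@@H]1N(c2ccccc2)C[C@H]3CCCN13 | intermediate
8 | (Z)-1-[(2-exo,5R)-3-phenyl-1,3-diazabicyclo[3.3.0]oct-2-yl]non-3-en-1-one, acyl group cis to H-5 | CCCCC/C=C\CC(=O)[C@@H]1N(c2ccccc2)C[C@H]3CCCN13 | intermediate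
9 | 1-(triphenylphosphoranylidene)propan-2-one | CC(=O)C=P(c1ccccc1)(c1ccccc1)c1ccccc1 | starting material
10 | 1-chloro-1-(triphenylphosphoranylidene)propan-2-one | CC(=O)C(Cl)=P(c1ccccc1)(c1ccccc1)c1ccccc1 | intermediate
11 | bromomagnesium enolate of 10 (γ-anion, not isolated) | C=C(O[Mg]Br)C(Cl)=P(c1ccccc1)(c1ccccc1)c1ccccc1 | intermediate
12 | aldol adduct aminal, (S)-carbinol at the future C12, present as its magnesium alkoxide and drawn as the alcohol (not isolated) | CCCCC/C=C\C[C@](O)(CC(=O)C(Cl)=P(c1ccccc1)(c1ccccc1)c1ccccc1)[C@@H]1N(c2ccccc2)C[C@H]3CCCN13 | intermediate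
13 | hydroxy aldehyde ylide, phosphonium chloride below pH 2 (not isolated) | CCCCC/C=C\C[C@](O)(CC(=O)C(Cl)=P(c1ccccc1)(c1ccccc1)c1ccccc1)C=O | intermediate
14 | (S)-2-chloro-4-hydroxy-4-[(Z)-oct-2-en-1-yl]cyclopent-2-en-1-one | CCCCC/C=C\C[C@@]1(O)C=C(Cl)C(=O)C1 | intermediate
15 | (4-carboxybutyl)triphenylphosphonium bromide | OC(=O)CCCC[P+](c1ccccc1)(c1ccccc1)c1ccccc1.[Br-] | starting material
16 | (tert-butyldimethylsilyloxy)acetaldehyde | CC(C)(C)[Si](C)(C)OCC=O | starting material
17 | (Z)-7-[(tert-butyldimethylsilyl)oxy]hept-5-enoic acid | CC(C)(C)[Si](C)(C)OC/C=C\CCCC(=O)O | intermediate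
18 | methyl (Z)-7-hydroxyhept-5-enoate | COC(=O)CCC/C=C\CO | intermediate
19 | methyl (Z)-7-oxohept-5-enoate | COC(=O)CCC/C=C\C=O | intermediate
20 | dilithium alkoxide enolate of 14 (not isolated) | CCCCC/C=C\C[C@@]1(O[Li])C=C(Cl)C(O[Li])=C1 | intermediate
21 | aldol diol, (7S,8R,12S) in prostanoid numbering | CCCCC/C=C\C[C@@]1(O)C=C(Cl)C(=O)[C@@H]1[C@H](/C=C\CCCC(=O)OC)O | intermediate
22 | punaglandin 8, (7S,8R,12S) in prostanoid numbering | CCCCC/C=C\C[C@@]1(O)C=C(Cl)C(=O)[C@@H]1[C@H](/C=C\CCCC(=O)OC)OC(C)=O | target

**Step count.** Total: 11 steps. Longest linear sequence: 7 steps (1, 2, 3, 4, 6, 10, 11).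

**Steps most likely to fail**

Step 6. Proton transfer from the readily enolised β,γ-unsaturated ketone to the basic ylide-enolate may compete with carbonyl addition. Facial control may also be weaker than for Grignard reagents, because the chelate model is carried over to an enolate; since the auxiliary is cleaved in the same flask, any leakage would appear directly as loss of enantiomeric purity. The fallback sets out from 8 and returns at 14, building the two bonds in separate, known operations. The bromomagnesium enolate of methyl acetate (LDA, methyl acetate, THF, −78 °C; MgBr2·OEt2) is added to 8 to give the β-hydroxy ester aminal F1, whose diastereomers can be separated while the auxiliary is still attached. Lithiated dimethyl (chloromethyl)phosphonate (3 equiv, THF, −78 °C) is acylated by the ester to give the α-chloro β-keto phosphonate aminal F2. Hydrolysis with 2% aq. HCl at 0 °C gives the hydroxy aldehyde keto phosphonate F3, and K2CO3/18-crown-6 in toluene closes the ring by intramolecular Horner–Wadsworth–Emmons reaction to 14.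

Step 10. The lithium aldol of a cyclic enolate with a small (Z)-alkenyl aldehyde may show low anti/syn discrimination at C7, and some Z to E isomerisation of the enal is possible. The fallback sets out from 14 and returns at 22, and makes the sequence stereoconvergent instead of relying on aldol stereocontrol. The aldol is run as described and the C7 epimers are separated; 21 goes on through step 11, while the 7-epi diol F4 is esterified with inversion under Mitsunobu conditions (AcOH, PPh3, DIAD, toluene, 0 °C), which should give 22 directly.

Step 11. The β-acetoxy ketone may lose acetic acid by base-induced elimination towards the cross-conjugated dienone, or acetylation of the hindered secondary alcohol may be too slow without a catalyst that also promotes that elimination. The fallback sets out from 14 and returns at 22, and forms the acetate at −78 °C by trapping the aldolate. 14 is silylated (TMSOTf, 2,6-lutidine, CH2Cl2, −78 °C) to the trimethylsilyl ether F5. Its lithium enolate (LDA, 1.1 equiv, THF, −78 °C) is combined with 19 and the lithium aldolate is acetylated in the flask with Ac2O at −78 °C, then quenched cold, to give the acetate silyl ether F6. HF·pyridine (THF, 0 °C) then frees the tertiary alcohol to give 22.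

**Further compounds**

F1 | step 6 | methyl (Z)-3-hydroxy-3-[(2-exo,5R)-3-phenyl-1,3-diazabicyclo[3.3.0]oct-2-yl]undec-5-enoate, (S)-carbinol at the future C12 | CCCCC/C=C\C[C@](O)(CC(=O)OC)[C@@H]1N(c2ccccc2)C[C@H]3CCCN13
F2 | step 6 | α-chloro β-keto phosphonate aminal (epimers at CHCl) | CCCCC/C=C\C[C@](O)(CC(=O)C(Cl)P(=O)(OC)OC)[C@@H]1N(c2ccccc2)C[C@H]3CCCN13
F3 | step 6 | hydroxy aldehyde keto phosphonate (epimers at CHCl) | CCCCC/C=C\C[C@](O)(CC(=O)C(Cl)P(=O)(OC)OC)C=O
F4 | step 10 | 7-epi diol, (7R,8R,12S) in prostanoid numbering | CCCCC/C=C\C[C@@]1(O)C=C(Cl)C(=O)[C@@H]1[C@@H](/C=C\CCCC(=O)OC)O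
F5 | step 11 | (S)-2-chloro-4-[(Z)-oct-2-en-1-yl]-4-(trimethylsilyloxy)cyclopent-2-en-1-one | CCCCC/C=C\C[C@@]1(O[Si](C)(C)C)C=C(Cl)C(=O)C1
F6 | step 11 | 12-O-trimethylsilyl punaglandin 8 | CCCCC/C=C\C[C@@]1(O[Si](C)(C)C)C=C(Cl)C(=O)[C@@H]1[C@H](/C=C\CCCC(=O)OC)OC(C)=O
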